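The vessel is closed, stirred and held at one temperature, and in it G turns to Z with J as catalyst.

| flask | G | J | time |
|---|---|---|---|
| Tuesday's | 0.300 M | 0.0300 M |  |
| Sunday's | 0.180 M | 0.0300 M |  |
| Monday's | 0.300 M | 0.0150 M |  |
| Friday's | 0.450 M | 0.0300 M |  |
| Wednesday's | 0.300 M | 0.0300 M | 380 min |

| run | time / min | [Z] / M |
|---|---|---|
| Tuesday's run | 30 | 0.020 |
| Tuesday's run | 60 | 0.050 |
| Tuesday's run | 90 | 0.081 |
| Tuesday's run | 120 | 0.100 |
| Tuesday's run | 150 | 0.134 |
| Sunday's run | 30 | 0.007 |
| Sunday's run | 60 | 0.028 |
| Sunday's run | 90 | 0.035 |
| Sunday's run | 120 | 0.044 |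
| Sunday's run | 150 | 0.060 |
| Monday's run | 30 | 0.015 |
| Monday's run | 60 | 0.030 |
| Monday's run | 90 | 0.050 |
| Monday's run | 120 | 0.072 |
| Monday's run | 150 | 0.099 |
| Friday's run | 30 | 0.040 |
| Friday's run | 60 | 0.089 |
| Friday's run | 90 | 0.146 |
| Friday's run | 120 | 0.212 |
| Friday's run | 150 | 0.272 |

(readings scatter by 0.003 M)

- Overall: G -> Z, with J as catalyst.
- Constant volume, constant temperature.
- An order is taken over about fifteen percent of the charge, up and down.

- apparent order in [J] of the starting rate, round the charge of the Tuesday's run (the rate where two percent of its G have turned into Z)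
- apparent order in [G] of the starting rate, round the charge of the Tuesday's run (the rate where two percent of its G have turned into Z) (one fixed amount of Z, the same in the runs compared)
- the Sunday's run starts with 0.120 M less of G than the Tuesday's run, and with no Z. Compared where both hold the same amount of G, once fifteen percent of what the Sunday's run was charged with has turned into Z, is the Sunday's run faster, slower or alike (within a tenth)?
- Z in the Wednesday's run at 380 min, as a share of the G charged

- I treated G like a draining tank with a lifetime, [G] divided by the rate. In Tuesday's run, from 90 min to 150 min, Z was made at 8.83 × 10⁻⁴ M min⁻¹ with [G] near 0.192 M and [Z] near 0.108 M, so I read a lifetime of 218 min.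
- Over the same times in Friday's run, [Z] stood near 0.209 M and the lifetime read 115 min, shorter than Tuesday's. Lifetime times [Z] read 1413 M·s and 1442 M·s, so I took the rate as [Z][G] over their mean, 1420 M·s: autocatalysis, with Z speeding its own making.
- [Z] and [G] add up to the charge, so under that rule the odds [Z]/[G] grow by a factor e in every 79.0 min, the odds time: that mean divided by the charge. Wednesday's flask has Tuesday's charge, so I carried Tuesday's run forward from 150 min, with 0.166 M of G left and 230 min to go.
- Bound from below: holding the lifetime at 218 min, too long once [Z] grows, gives 80.7 %.
- Bound from above: under that rule the lifetime reaches the odds time when [Z] equals Tuesday's charge, and holding it there throughout gives 97.0 %.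
- Tightened: the odds start at 0.807 and 2.91 odds times pass, which gives 93.7 %. I committed to that.
- The forecast, on the ground that “the product speeds the reaction”, gave 0.55 in [J], 1.45 in [G], slower and 78 %, which is below my lower bound.

The flask gave 93.6 %, above my lower bound and below my upper bound, with orders 0.92 in [J] and 1.1 in [G], and Sunday's run came out slower.

    J + G → Z + J (0.1014 L mol⁻¹ min⁻¹)
    2 J → 2 Xa (0.3168 L mol⁻¹ min⁻¹)
    G + Z → 2 Z (0.03924 L mol⁻¹ min⁻¹)

At the point of equal [G] asked about, Sunday's run went at 0.37 of the rate of Tuesday's run. Wednesday's odds reached 14.6, which, counted from the odds read in Tuesday's run at 150 min, is 2.90 odds times at 79.5 min each. Reckoned with the charge of Sunday's run, the odds time comes to 132 min. In Sunday's run Z stood at a quarter of the charge at 112 min, and the odds must grow by a factor 3 for Z to reach half of it, so the count gives 257 min, later than the flask's 232 min.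

The numbers in the tables were generated by integration with made-up constants; noise was put on by code.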